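The readings come from a simulation from invented constants, and the scatter is random.

One round of the catalyst makes one product and uses one reagent, so I count rounds. The flasks:

in all of them: starting material 0.050 M; free catalyst 0.80 mM
- ochre: reagent 0.036 M; run made earlier
- teal: reagent 0.55 M; run made earlier
- elm: reagent 0.0250 M; time 12 h
- cedar: reagent 0.0500 M; time 12 h
- ash: reagent 0.100 M; time 12 h
- maple: reagent 0.200 M; time 12 h
- larch: reagent 0.400 M; time 12 h

- ochre (time / h: product / %): 0.667: 2.1; 1.00: 3.2; 2.00: 6.9; 3.00: 10.0; 5.00: 16.4; 8.00: 25.7
- teal (time / h: product / %): 0.500: 0.7; 1.50: 1.1; 3.00: 1.9; 5.00: 3.4; 6.00: 4.5; 8.00: 5.7

(each reading ± 0.3 percentage points)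

- reactions considered so far: reagent + catalyst intermediate B <-> idle complex; catalyst intermediate B -> free catalyst + product; starting material + catalyst intermediate A <-> catalyst intermediate B; reagent + free catalyst -> catalyst intermediate A
- "hardly changes" means that all values lie within two and a half points (for a concentration: within two and a half percent of the largest)

* amount of product at the end, in percent of the starting material charged for elm, cedar, ash, maple, larch, in this order
* how the row runs (rises, then falls / falls all the way / falls, then rises / hardly changes / rises all the way)

The unit of my count is the round share, the part of the starting material that one round of the whole catalyst charge turns into product: 1.60%. The round time, τ, is the hours one round takes, that is, the time multiplied by the round share and divided by the product reached.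

Ochre at 8.00 h gives τ = 0.498 h, and teal gives 2.25 h, a slower round at the higher reagent charge. Reagent can hold catalyst intermediate B in the idle complex, so I take τ as a straight line in reagent concentration. It climbs by 0.340 h for each 0.100 M of reagent, which is the charge of ash, and its value at zero reagent is 0.376 h.

On that line, elm has τ = 0.461 h and larch has 1.74 h. Dividing 12 h by τ and multiplying by the round share gives my row: 41.7%, 35.2%, 26.8%, 18.2%, 11.1%. It falls all the way. Reagent is the limiting reagent in elm, whose charge allows 31.2 rounds, or 50.0% product, and my count stays under that.

The weak link is elm's late hours. By my count its reagent ends near 0.00416 M, below the 0.0231 M that ochre reached, so the line is unproved there. Ochre's easing is slight: its last reading lies 0.7 percentage points below what the pace of its first 3.00 h, carried on from its reading at 5.00 h, gives, against a scatter of 0.3 points on each reading, while starting material fell as well. I therefore keep elm's figure as an upper edge, with a margin of 6.5 points over cedar.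

The forecast gives 31%, 40%, 32%, 20%, 11%, a row that rises, then falls, and says “Elm is starved as its reagent runs down”. Its row climbs from elm to cedar, where mine falls.

The flask gives 40.0%, 35.0%, 27.2%, 18.7%, 11.4%: the row falls all the way, from these steps:

    reagent + catalyst intermediate B ⇌ idle complex, settled at all times (K = 28.0 M⁻¹)
    catalyst intermediate B → free catalyst + product (k = 8.46 h⁻¹)
    starting material + catalyst intermediate A ⇌ catalyst intermediate B (K = 12.8 M⁻¹, k = 387 M⁻¹ h⁻¹)
    reagent + free catalyst → catalyst intermediate A (k = 8600 M⁻¹ h⁻¹)

Counted from these ends, the round time is 0.480 h in elm and 1.68 h in larch. The largest single effect on the fall from elm to larch is the binding of reagent to catalyst intermediate B into the idle complex: without that binding, the change from −29 points becomes 0.95 points. At 12.0 h, the idle complex in larch holds 77.0% of the catalyst charged.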